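**Strategy.** Ring B (O1, C2, C3, C3a, C7a) is disconnected at C3–C3a and C7a–O1. In ring A, C7a lies between the methoxy-bearing C7 and C3a, so 4-iodo-3-methoxybenzaldehyde has iodine on the future C7a and one free ortho C–H, the future C3a. A palladium/norbornene annulation joins this iodide to an enantiopure cis-epoxide carrying ring C (as its pivalate) and a silyloxymethyl group. The ortho carbon takes the epoxide carbon bearing CH2OTBS with inversion and the ipso carbon takes the epoxide oxygen, giving the trans-2,3-dihydrobenzofuran in one operation. The C5 formyl group then needs only Wittig, desilylation and DIBAL-H steps.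

Key step: step 5

Assumption: compounds 3 and 7 are taken as catalogue items, and the (R,R)-salen manganese catalyst is taken to give the (2R,3S)-cis-epoxide by analogy with cis-β-methylstyrene and cis-cinnamate esters. C5 is carried as an aldehyde so that no oxidation is ever run on a free syringyl phenol.

**Step 1**
Reactants: 1 4-bromo-2,6-dimethoxyphenol
Product: 2 4-bromo-2,6-dimethoxyphenyl pivalate
Conditions: PivCl, Et3N, DMAP (cat.), CH2Cl2, 0 °C to rt
Reagents that add atoms: pivaloyl chloride, CC(C)(C)C(Cl)=O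
Why: DMAP-catalysed O-acylation of the hindered phenol gives a robust aryl ester that masks the phenol and makes ring C electron-poorer for the later steps.

**Step 2**
Reactants: 2 4-bromo-2,6-dimethoxyphenyl pivalate; 3 tert-butyldimethyl(prop-2-yn-1-yloxy)silane
Product: 4 4-[3-(tert-butyldimethylsilyloxy)prop-1-yn-1-yl]-2,6-dimethoxyphenyl pivalate
Conditions: PdCl2(PhCN)2 (3 mol%), [HP(t-Bu)3]BF4 (6 mol%), CuI (2 mol%), i-Pr2NH, 1,4-dioxane, rt
Reagents that add atoms: none
Why: Sonogashira coupling, in which the bulky electron-rich trialkylphosphine should allow oxidative addition of the electron-rich aryl bromide near room temperature while the pivalate and silyl ether stay inert.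

**Step 3**
Reactants: 4 4-[3-(tert-butyldimethylsilyloxy)prop-1-yn-1-yl]-2,6-dimethoxyphenyl pivalate
Product: 5 4-[(Z)-3-(tert-butyldimethylsilyloxy)prop-1-en-1-yl]-2,6-dimethoxyphenyl pivalate
Conditions: H2 (1 atm), Pd/CaCO3 poisoned with Pb(OAc)2, quinoline, EtOAc, rt, stopped after one equivalent of H2
Reagents that add atoms: none
Why: Lindlar semihydrogenation delivers both hydrogens to one face of the adsorbed alkyne, so the (Z)-alkene should form, and the poisoned surface should stop at the alkene.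

**Step 4**
Reactants: 5 4-[(Z)-3-(tert-butyldimethylsilyloxy)prop-1-en-1-yl]-2,6-dimethoxyphenyl pivalate
Product: 6 4-[(2R,3S)-3-(tert-butyldimethylsilyloxymethyl)oxiran-2-yl]-2,6-dimethoxyphenyl pivalate (cis-epoxide; aryl carbon R, CH2OTBS carbon S)
Conditions: (R,R)-N,N'-bis(3,5-di-tert-butylsalicylidene)-1,2-cyclohexanediaminomanganese chloride [(R,R)-Mn(salen)Cl, 5 mol%], 4-phenylpyridine N-oxide (20 mol%), aq. NaOCl (pH 11.3), CH2Cl2, 0 °C
Reagents that add atoms: sodium hypochlorite, [Na+].[O-]Cl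
Why: Jacobsen–Katsuki epoxidation of a cis-disubstituted aryl alkene, in which side-on approach of the alkene to the oxo-manganese species of the (R,R)-salen complex should set both epoxide stereocentres, with the N-oxide additive limiting leakage to the trans-epoxide.

**Step 5**
Reactants: 6 4-[(2R,3S)-3-(tert-butyldimethylsilyloxymethyl)oxiran-2-yl]-2,6-dimethoxyphenyl pivalate; 7 4-iodo-3-methoxybenzaldehyde
Product: 8 4-[(2S,3R)-3-(tert-butyldimethylsilyloxymethyl)-5-formyl-7-methoxy-2,3-dihydro-1-benzofuran-2-yl]-2,6-dimethoxyphenyl pivalate (2,3-trans)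
Conditions: Pd(OAc)2 (10 mol%), XPhos (20 mol%), isopropyl norborn-5-ene-2-carboxylate (50 mol%), K2CO3 (2 equiv), 7 (1.5 equiv), 1,4-dioxane, 90 °C
Reagents that add atoms: none
Why: Proposed new method: oxidative addition of 7 to zerovalent palladium, norbornene insertion and C–H palladation at the only free ortho carbon should give an aryl–norbornyl palladacycle of divalent palladium, which opens epoxide 6 by SN2 attack at the CH2OTBS-bearing carbon to a tetravalent palladium alkyl; C3–C3a reductive elimination and norbornene extrusion then leave an ortho,ortho'-disubstituted arylpalladium alkoxide. The closest known reaction type is the palladium/norbornene annulation of aryl iodides with terminal epoxides to 2-substituted 2,3-dihydrobenzofurans; its use on a 2,3-disubstituted epoxide is the untested part. Ring B closes by C7a–O1 reductive elimination from a six-membered oxapalladacycle, the epoxide oxygen keeping its bond to C2. No stereocentre is created: C2 is carried over unchanged because its C–O bond is never broken, and C3 is inverted once (backside attack by palladium, then retentive C–C reductive elimination), so the cis-epoxide maps onto the trans-(2S,3R) product. The step needs attack at C3 instead of the benzylic C2; the 4-pivaloyloxy group and the two meta-methoxy groups make ring C net electron-poor and so disfavour a cation-like benzylic opening, the silyl ether keeps the inductive deactivation of C3 small, and the methoxy-blocked ortho position of 7 allows only one alkylation. Dioxane, in which KI is barely soluble, is chosen to suppress iodide-mediated opening of the epoxide, which would erode the stereochemical course.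

**Step 6**
Reactants: 8 4-[(2S,3R)-3-(tert-butyldimethylsilyloxymethyl)-5-formyl-7-methoxy-2,3-dihydro-1-benzofuran-2-yl]-2,6-dimethoxyphenyl pivalate
Product: 9 ethyl (E)-3-[(2S,3R)-3-(tert-butyldimethylsilyloxymethyl)-2-(3,5-dimethoxy-4-pivaloyloxyphenyl)-7-methoxy-2,3-dihydro-1-benzofuran-5-yl]prop-2-enoate
Conditions: Ph3P=CHCO2Et, toluene, 60 °C
Reagents that add atoms: ethyl (triphenylphosphoranylidene)acetate, CCOC(=O)C=P(c1ccccc1)(c1ccccc1)c1ccccc1
Why: Wittig olefination with a stabilised ylide should give the (E)-enoate under neutral conditions that leave the pivalate, the silyl ether and both stereocentres untouched.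

**Step 7**
Reactants: 9 ethyl (E)-3-[(2S,3R)-3-(tert-butyldimethylsilyloxymethyl)-2-(3,5-dimethoxy-4-pivaloyloxyphenyl)-7-methoxy-2,3-dihydro-1-benzofuran-5-yl]prop-2-enoate
Product: 10 ethyl (E)-3-[(2S,3R)-2-(3,5-dimethoxy-4-pivaloyloxyphenyl)-3-(hydroxymethyl)-7-methoxy-2,3-dihydro-1-benzofuran-5-yl]prop-2-enoate
Conditions: Bu4NF, AcOH (1:1), THF, 0 °C to rt
Reagents that add atoms: none
Why: Fluoride-mediated desilylation of the primary silyl ether, buffered with acetic acid so that neither the aryl pivalate nor the enoate is attacked.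

**Step 8**
Reactants: 10 ethyl (E)-3-[(2S,3R)-2-(3,5-dimethoxy-4-pivaloyloxyphenyl)-3-(hydroxymethyl)-7-methoxy-2,3-dihydro-1-benzofuran-5-yl]prop-2-enoate
Product: 11 4-[(2S,3R)-3-(hydroxymethyl)-5-[(E)-3-hydroxyprop-1-en-1-yl]-7-methoxy-2,3-dihydro-1-benzofuran-2-yl]-2,6-dimethoxyphenol (target)
Conditions: i-Bu2AlH (DIBAL-H, 7 equiv), CH2Cl2, −78 to −20 °C; aq. Rochelle salt
Reagents that add atoms: none
Why: DIBAL-H should perform 1,2-reduction of the enoate to the allylic alcohol and reductively cleave the aryl pivalate in the same operation, so the free phenol appears only at the end and never meets an oxidant or a base.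

**Compound list**
1 | 4-bromo-2,6-dimethoxyphenol | COc1cc(Br)cc(OC)c1O | starting material
2 | 4-bromo-2,6-dimethoxyphenyl pivalate | COc1cc(Br)cc(OC)c1OC(=O)C(C)(C)C | intermediate
3 | tert-butyldimethyl(prop-2-yn-1-yloxy)silane | C#CCO[Si](C)(C)C(C)(C)C | starting material
4 | 4-[3-(tert-butyldimethylsilyloxy)prop-1-yn-1-yl]-2,6-dimethoxyphenyl pivalate | COc1cc(C#CCO[Si](C)(C)C(C)(C)C)cc(OC)c1OC(=O)C(C)(C)C | intermediate
5 | 4-[(Z)-3-(tert-butyldimethylsilyloxy)prop-1-en-1-yl]-2,6-dimethoxyphenyl pivalate | COc1cc(/C=C\CO[Si](C)(C)C(C)(C)C)cc(OC)c1OC(=O)C(C)(C)C | intermediate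
6 | 4-[(2R,3S)-3-(tert-butyldimethylsilyloxymethyl)oxiran-2-yl]-2,6-dimethoxyphenyl pivalate (cis) | COc1cc([C@H]2O[C@H]2CO[Si](C)(C)C(C)(C)C)cc(OC)c1OC(=O)C(C)(C)C | intermediate
7 | 4-iodo-3-methoxybenzaldehyde | COc1cc(C=O)ccc1I | starting material
8 | 4-[(2S,3R)-3-(tert-butyldimethylsilyloxymethyl)-5-formyl-7-methoxy-2,3-dihydro-1-benzofuran-2-yl]-2,6-dimethoxyphenyl pivalate (trans) | COc1cc([C@H]2Oc3c(OC)cc(C=O)cc3[C@@H]2CO[Si](C)(C)C(C)(C)C)cc(OC)c1OC(=O)C(C)(C)C | intermediate
9 | ethyl (E)-3-[(2S,3R)-3-(tert-butyldimethylsilyloxymethyl)-2-(3,5-dimethoxy-4-pivaloyloxyphenyl)-7-methoxy-2,3-dihydro-1-benzofuran-5-yl]prop-2-enoate | COc1cc([C@H]2Oc3c(OC)cc(/C=C/C(=O)OCC)cc3[C@@H]2CO[Si](C)(C)C(C)(C)C)cc(OC)c1OC(=O)C(C)(C)C | intermediate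
10 | ethyl (E)-3-[(2S,3R)-2-(3,5-dimethoxy-4-pivaloyloxyphenyl)-3-(hydroxymethyl)-7-methoxy-2,3-dihydro-1-benzofuran-5-yl]prop-2-enoate | COc1cc([C@H]2Oc3c(OC)cc(/C=C/C(=O)OCC)cc3[C@@H]2CO)cc(OC)c1OC(=O)C(C)(C)C | intermediate
11 | 4-[(2S,3R)-3-(hydroxymethyl)-5-[(E)-3-hydroxyprop-1-en-1-yl]-7-methoxy-2,3-dihydro-1-benzofuran-2-yl]-2,6-dimethoxyphenol | COc1cc([C@H]2Oc3c(OC)cc(/C=C/CO)cc3[C@@H]2CO)cc(OC)c1O | target

**Totals.** Total step count: 8. Longest linear sequence: 8 steps (1 to 11); 3 and 7 enter as purchased compounds.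

**Steps most likely to fail**

Step 5 (Proposed new method). Palladium may attack the benzylic epoxide carbon and give the regioisomeric ring, the hindered internal epoxide may not be opened at all, or the secondary benzylic palladium alkoxide may lose a β-hydride instead of closing ring B. The fallback leaves the epoxide route and uses known chemistry only; it sets out from bromide 2 and comes back at target 11.
- Stille hydroxymethylation of 2 (Bu3SnCH2OH, Pd(PPh3)4, dioxane, 90 °C) should give 4-(hydroxymethyl)-2,6-dimethoxyphenyl pivalate F1.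
- Mitsunobu etherification with commercial 4-hydroxy-3-iodo-5-methoxybenzaldehyde (PPh3, DIAD, THF) should give 4-[(4-formyl-2-iodo-6-methoxyphenoxy)methyl]-2,6-dimethoxyphenyl pivalate F2.
- Wittig reaction with Ph3P=CHCO2Et should give ethyl (E)-3-{4-[(3,5-dimethoxy-4-pivaloyloxyphenyl)methoxy]-3-iodo-5-methoxyphenyl}prop-2-enoate F3.
- Pd(PPh3)4-catalysed coupling of the aryl iodide with methyl diazoacetate (Et3N, Bu4NBr, MeCN, rt) should give the aryl diazoacetate, methyl 2-diazo-2-{2-[(3,5-dimethoxy-4-pivaloyloxyphenyl)methoxy]-5-[(E)-3-ethoxy-3-oxoprop-1-en-1-yl]-3-methoxyphenyl}acetate F4.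
- Intramolecular carbenoid insertion into the benzylic ether C–H bond with dirhodium tetrakis[N-phthaloyl-(R)-tert-leucinate], Rh2(R-PTTL)4, in toluene at −60 °C should close ring B as the cis ester, methyl (2S,3R)-2-(3,5-dimethoxy-4-pivaloyloxyphenyl)-5-[(E)-3-ethoxy-3-oxoprop-1-en-1-yl]-7-methoxy-2,3-dihydro-1-benzofuran-3-carboxylate F5. The catalyst enantiomer is to be chosen so that C2 is S.
- DBU in toluene should epimerise C3 to the trans ester, methyl (2S,3S)-2-(3,5-dimethoxy-4-pivaloyloxyphenyl)-5-[(E)-3-ethoxy-3-oxoprop-1-en-1-yl]-7-methoxy-2,3-dihydro-1-benzofuran-3-carboxylate F6.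
- Excess DIBAL-H should then reduce both esters and cleave the pivalate to give 11.

Step 4. The stepwise oxygen transfer from the manganese-oxo species may pass through a benzylic radical that rotates before ring closure, leaking to the trans-epoxide, or the facial selectivity may be insufficient. The fallback sets out from alkene 5 and comes back at epoxide 6.
- Bu4NF/AcOH should give the free allylic alcohol, 4-[(Z)-3-hydroxyprop-1-en-1-yl]-2,6-dimethoxyphenyl pivalate F7.
- Sharpless asymmetric epoxidation (Ti(OiPr)4, L-(+)-diethyl tartrate, t-BuOOH, 4 Å sieves, CH2Cl2, −20 °C) is a concerted, hydroxyl-directed oxygen transfer that keeps the alkene geometry. It should give the cis-epoxy alcohol, 4-[(2R,3S)-3-(hydroxymethyl)oxiran-2-yl]-2,6-dimethoxyphenyl pivalate F8.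
- TBSCl/imidazole returns to 6.

Step 3. Over-reduction to the saturated chain or Z-to-E isomerisation on the catalyst surface would later feed the wrong diastereomer into the key step. The fallback bypasses the alkyne; it sets out from alkyne 3 (used with bromide 2) and comes back at alkene 5.
- Rhodium-catalysed trans-hydroboration of 3 with pinacolborane ([Rh(cod)Cl]2, P(i-Pr)3, Et3N, cyclohexane, rt) should give the (Z)-alkenylboronate, tert-butyldimethyl{[(Z)-3-(4,4,5,5-tetramethyl-1,3,2-dioxaborolan-2-yl)prop-2-en-1-yl]oxy}silane F9.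
- Stereoretentive Suzuki–Miyaura coupling with 2 (PdCl2(dppf), K3PO4, THF/H2O, 60 °C) should give 5.

**Further compounds**
F1 | step 5 | 4-(hydroxymethyl)-2,6-dimethoxyphenyl pivalate | COc1cc(CO)cc(OC)c1OC(=O)C(C)(C)C
F2 | step 5 | 4-[(4-formyl-2-iodo-6-methoxyphenoxy)methyl]-2,6-dimethoxyphenyl pivalate | COc1cc(COc2c(I)cc(C=O)cc2OC)cc(OC)c1OC(=O)C(C)(C)C
F3 | step 5 | ethyl (E)-3-{4-[(3,5-dimethoxy-4-pivaloyloxyphenyl)methoxy]-3-iodo-5-methoxyphenyl}prop-2-enoate | COc1cc(COc2c(I)cc(/C=C/C(=O)OCC)cc2OC)cc(OC)c1OC(=O)C(C)(C)C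
F4 | step 5 | methyl 2-diazo-2-{2-[(3,5-dimethoxy-4-pivaloyloxyphenyl)methoxy]-5-[(E)-3-ethoxy-3-oxoprop-1-en-1-yl]-3-methoxyphenyl}acetate | COc1cc(COc2c(OC)cc(/C=C/C(=O)OCC)cc2C(=[N+]=[N-])C(=O)OC)cc(OC)c1OC(=O)C(C)(C)C
F5 | step 5 | methyl (2S,3R)-2-(3,5-dimethoxy-4-pivaloyloxyphenyl)-5-[(E)-3-ethoxy-3-oxoprop-1-en-1-yl]-7-methoxy-2,3-dihydro-1-benzofuran-3-carboxylate (cis) | COc1cc([C@H]2Oc3c(OC)cc(/C=C/C(=O)OCC)cc3[C@H]2C(=O)OC)cc(OC)c1OC(=O)C(C)(C)C
F6 | step 5 | methyl (2S,3S)-2-(3,5-dimethoxy-4-pivaloyloxyphenyl)-5-[(E)-3-ethoxy-3-oxoprop-1-en-1-yl]-7-methoxy-2,3-dihydro-1-benzofuran-3-carboxylate (trans) | COc1cc([C@H]2Oc3c(OC)cc(/C=C/C(=O)OCC)cc3[C@@H]2C(=O)OC)cc(OC)c1OC(=O)C(C)(C)C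
F7 | step 4 | 4-[(Z)-3-hydroxyprop-1-en-1-yl]-2,6-dimethoxyphenyl pivalate | COc1cc(/C=C\CO)cc(OC)c1OC(=O)C(C)(C)C
F8 | step 4 | 4-[(2R,3S)-3-(hydroxymethyl)oxiran-2-yl]-2,6-dimethoxyphenyl pivalate (cis) | COc1cc([C@H]2O[C@H]2CO)cc(OC)c1OC(=O)C(C)(C)C
F9 | step 3 | tert-butyldimethyl{[(Z)-3-(4,4,5,5-tetramethyl-1,3,2-dioxaborolan-2-yl)prop-2-en-1-yl]oxy}silane | CC(C)(C)[Si](C)(C)OC/C=C\B1OC(C)(C)C(C)(C)O1
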